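**Retrosynthetic overview**
- Feature: the benzene ring of the dihydroisocoumarin (C4a'-C5'-C6'-C7'-C8'-C8a') is hexasubstituted, with oxygen at C6' and C8' in a 1,3-relationship. This pattern corresponds to a four-carbon 1,3-dioxygenated diene (C5'-C6'-C7'-C8') joined to a two-carbon ynoate (C4a'-C8a', ester carbon = C1').
- Last disconnection: the pyranone ring (O1-C2-C3-C4) comes from a 4-hydroxy-2,6-dimethoxyphenyl ring and tert-butyl but-2-ynoate. That ring is locally symmetric, so either ortho site gives the 6-substituted chromone, and chelation-directed dealkylation then frees 5-OH.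
- Next: the lactone O2'-C1' bond comes from the (R)-silyloxypropyl arm and the methyl ester.
- Key: C5'-C4a' and C8'-C8a' form by [4+2] of a 1-methoxy-1,3-bis(silyloxy)diene that already carries the bridge CH2-aryl with an (R)-5-silyloxyhex-2-ynoate, aromatised by loss of methanol. The diene comes from 4-hydroxy-2,6-dimethoxybenzaldehyde; the ynoate comes from (R)-propylene oxide, the only source of chirality.
- Ring order: isocoumarin benzene ring, then δ-lactone, then γ-pyranone.

Key step: step 8

Remark on the chemistry: primed locants belong to the dihydroisocoumarin (C1' lactone carbonyl, C3' stereocentre, C5' bridge-bearing carbon) and unprimed locants to the chromone. The C1=C2 geometry of the silyl ketene acetal and the E/Z ratio of the aryloxycrotonate are taken as inconsequential, because both are lost or reset in the following step.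

**Route**

Step 1
Reactants: 1 4-hydroxy-2,6-dimethoxybenzaldehyde
Product: 2 4-(benzyloxy)-2,6-dimethoxybenzaldehyde
Conditions: BnBr, K2CO3, DMF, rt to 50 °C
Reagents that add atoms: benzyl bromide, BrCc1ccccc1
Why: Williamson etherification of the single phenol, made more acidic by the para formyl group, should be clean under carbonate conditions that leave the aldehyde and the methyl ethers alone.

Step 2
Reactants: 2 4-(benzyloxy)-2,6-dimethoxybenzaldehyde; 3 Meldrum's acid (2,2-dimethyl-1,3-dioxane-4,6-dione)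
Product: 7 3-[4-(benzyloxy)-2,6-dimethoxyphenyl]propanoic acid, via arylidene Meldrum's acid 4 (not isolated), via benzyl Meldrum's acid 5 (not isolated), via benzylmalonic acid 6 (not isolated)
Conditions: HCO2H-Et3N (5:2), 95-100 °C; then 1 M HCl
Reagents that add atoms: water, O (the equivalent released in the condensation stage re-enters in the ring hydrolysis)
Why: This is the known one-pot Knoevenagel condensation, formate transfer reduction of the strongly electrophilic arylidene, ring hydrolysis and decarboxylation that turns ArCHO into ArCH2CH2CO2H, and because no metal catalyst is present the benzyl ether should survive.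

Step 3
Reactants: 7 3-[4-(benzyloxy)-2,6-dimethoxyphenyl]propanoic acid; 8 methyl propionate
Product: 11 methyl 5-[4-(benzyloxy)-2,6-dimethoxyphenyl]-2-methyl-3-oxopentanoate (racemic at C2), via acyl imidazolide 9 (not isolated), via lithium enolate 10 (not isolated)
Conditions: 7, CDI, THF, rt; separately 8 (excess), LDA, THF, −78 °C; combine at −78 °C; 1 M HCl quench
Reagents that add atoms: none
Why: A crossed Claisen acylation of the preformed ester enolate by the acyl imidazolide joins C6' to C7' and so brings in C7', its methyl group and C8' in one operation, the surplus enolate taking up the imidazole N-H and the acidic product, and the labile C2 centre may stay racemic because it becomes sp2 in step 4.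

Step 4
Reactants: 11 methyl 5-[4-(benzyloxy)-2,6-dimethoxyphenyl]-2-methyl-3-oxopentanoate
Product: 12 methyl 5-[4-(benzyloxy)-2,6-dimethoxyphenyl]-2-methyl-3-(trimethylsilyloxy)pent-2-enoate (E/Z mixture)
Conditions: Me3SiCl, Et3N, toluene, rt, 72 h; filtration under Ar
Reagents that add atoms: chlorotrimethylsilane, C[Si](C)(C)Cl
Why: Soft enolisation and O-silylation of the β-ketoester with Me3SiCl and Et3N is the standard first stage of bis(silyloxy)diene synthesis and should give the ester-conjugated silyl enol ether, whose E/Z ratio is of no consequence.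

Step 5
Reactants: 12 methyl 5-[4-(benzyloxy)-2,6-dimethoxyphenyl]-2-methyl-3-(trimethylsilyloxy)pent-2-enoate
Product: 14 (3Z)-5-[4-(benzyloxy)-2,6-dimethoxyphenyl]-1-methoxy-2-methyl-1,3-bis(trimethylsilyloxy)penta-1,3-diene, via lithium dienolate 13 (not isolated)
Conditions: LDA, THF, −78 °C; Me3SiCl, −78 °C to rt; hexane, filtration under Ar, used crude
Reagents that add atoms: chlorotrimethylsilane, C[Si](C)(C)Cl
Why: Kinetic γ-deprotonation of the vinylogous ester by LDA followed by O-silylation of the dienolate is the standard second stage, and allylic strain against the C2 methyl group and the ketene acetal should place the CH2Ar group trans to C2, which is the 3Z geometry.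

Step 6
Reactants: 15 methyl propiolate; 16 (R)-propylene oxide [(R)-2-methyloxirane]
Product: 18 methyl (R)-5-hydroxyhex-2-ynoate, via lithium acetylide 17 (not isolated)
Conditions: 15, n-BuLi, THF, −78 °C; BF3·OEt2; 16, −78 °C; aqueous quench
Reagents that add atoms: none
Why: In this Yamaguchi-Hirao alkynylation the BF3-activated epoxide is opened in an SN2 manner at its unsubstituted carbon by the lithium acetylide at −78 °C, so the C-O bond at the stereocentre is never broken and the R configuration of C3' comes unchanged from the chiral pool.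

Step 7
Reactants: 18 methyl (R)-5-hydroxyhex-2-ynoate
Product: 19 methyl (R)-5-(tert-butyldimethylsilyloxy)hex-2-ynoate
Conditions: TBSCl, imidazole, DMF, rt
Reagents that add atoms: tert-butyldimethylsilyl chloride, CC(C)(C)[Si](C)(C)Cl
Why: Imidazole-promoted silylation of the secondary alcohol gives a TBS ether robust enough for 150 °C and for the mild acid work-up of step 8, without touching the base-sensitive ynoate.

Step 8
Reactants: 14 (3Z)-5-[4-(benzyloxy)-2,6-dimethoxyphenyl]-1-methoxy-2-methyl-1,3-bis(trimethylsilyloxy)penta-1,3-diene; 19 methyl (R)-5-(tert-butyldimethylsilyloxy)hex-2-ynoate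
Product: 22 methyl 3-[4-(benzyloxy)-2,6-dimethoxybenzyl]-2-[(2R)-2-(tert-butyldimethylsilyloxy)propyl]-4,6-dihydroxy-5-methylbenzoate, via cyclohexadiene adduct 20 (not isolated), via bis-TMS resorcylate 21 (not isolated)
Conditions: neat, 19 in excess (3 equiv, surplus recovered), sealed tube, Ar, 150 °C, 24-48 h; then 0.5 M HCl-THF, 0 °C
Reagents that add atoms: none
Why: The three oxygen donors of 14 raise its HOMO and put the largest coefficient on the terminal carbon C5', which bonds ahead to the electrophilic β-carbon C4a' of ynoate 19 while the ketene acetal carbon C8' closes on the α-carbon C8a' in a concerted but strongly asynchronous normal-demand Diels-Alder reaction. Adduct 20 then loses methanol by 1,4-elimination (OMe from C8', H from C5') to give arene 21, and dilute acid strips the two aryl TMS ethers but not the secondary TBS ether. The closest known reaction type is the benzannulation of 1-alkoxy-1,3-bis(silyloxy)dienes with alk-2-ynoates to 6-alkylresorcylates. The one new ring, the six-membered carbocycle, closes by intermolecular [4+2] cycloaddition that makes both σ bonds, the sp3 centres of 20 vanish on aromatisation so that no stereocentre is created, and C3' lies two atoms away from the alkyne and is untouched. The only selectivity needed is regiochemical, and it is secured by the matched polarisation of donor terminus and acceptor β-carbon, while the 3Z geometry keeps the CH2Ar group on the outside of the s-cis diene and rules out a 1,5-hydrogen shift. Both bonding termini C5' and C4a' carry a CH2 substituent, so the reaction is run neat and hot with the cheaper ynoate in excess to outrun decay of the diene.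

Step 9
Reactants: 22 methyl 3-[4-(benzyloxy)-2,6-dimethoxybenzyl]-2-[(2R)-2-(tert-butyldimethylsilyloxy)propyl]-4,6-dihydroxy-5-methylbenzoate
Product: 23 methyl 3-[4-(benzyloxy)-2,6-dimethoxybenzyl]-2-[(2R)-2-(tert-butyldimethylsilyloxy)propyl]-4,6-diisopropoxy-5-methylbenzoate
Conditions: i-PrI (excess), Cs2CO3, DMF, 55 °C
Reagents that add atoms: 2-iodopropane, CC(C)I
Why: Williamson etherification of both caesium phenoxides in DMF should overcome the ortho crowding and the hydrogen bond of the C8' hydroxyl, and isopropyl ethers are chosen because aryl esters would migrate to the free phenoxide of step 12 whereas these ethers stand hydrogenolysis, carbonate and TFA and are later cleaved by BCl3 in preference to an unchelated methyl ether.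

Step 10
Reactants: 23 methyl 3-[4-(benzyloxy)-2,6-dimethoxybenzyl]-2-[(2R)-2-(tert-butyldimethylsilyloxy)propyl]-4,6-diisopropoxy-5-methylbenzoate
Product: 25 (3R)-5-[4-(benzyloxy)-2,6-dimethoxybenzyl]-6,8-diisopropoxy-3,7-dimethylisochroman-1-one, via hydroxy ester 24 (not isolated)
Conditions: TBAF, THF, 0 °C to 45 °C; aqueous work-up
Reagents that add atoms: none
Why: Fluoride cleaves the Si-O bond and the released secondary alkoxide closes the δ-lactone by 6-exo-trig transesterification on the neighbouring methyl ester, the C3'-O bond staying intact so that the R configuration is retained.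

Step 11
Reactants: 25 (3R)-5-[4-(benzyloxy)-2,6-dimethoxybenzyl]-6,8-diisopropoxy-3,7-dimethylisochroman-1-one
Product: 26 (3R)-5-(4-hydroxy-2,6-dimethoxybenzyl)-6,8-diisopropoxy-3,7-dimethylisochroman-1-one
Conditions: H2 (1 atm), 10% Pd/C, EtOAc-MeOH, rt
Reagents that add atoms: none
Why: Catalytic hydrogenolysis removes the only benzylic C-O bond, since the lactone oxygen sits on a homobenzylic carbon and the isopropyl and methyl ethers and the diarylmethane are inert.

Step 12
Reactants: 26 (3R)-5-(4-hydroxy-2,6-dimethoxybenzyl)-6,8-diisopropoxy-3,7-dimethylisochroman-1-one; 27 tert-butyl but-2-ynoate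
Product: 28 tert-butyl (E)-3-(4-{[(3R)-6,8-diisopropoxy-3,7-dimethyl-1-oxoisochroman-5-yl]methyl}-3,5-dimethoxyphenoxy)but-2-enoate (E major)
Conditions: K2CO3, DMF, 80 °C
Reagents that add atoms: none
Why: Base-mediated oxa-Michael addition of the unhindered phenoxide to the β-carbon of the alkynoate is the first half of the aryloxycrotonate route to chromones, the tert-butyl ester blocks transesterification, no acyl group is present that could migrate, phosphine catalysts are avoided because they divert but-2-ynoates to γ-addition, and the mainly E geometry is corrected in step 13.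

Step 13
Reactants: 28 tert-butyl (E)-3-(4-{[(3R)-6,8-diisopropoxy-3,7-dimethyl-1-oxoisochroman-5-yl]methyl}-3,5-dimethoxyphenoxy)but-2-enoate
Product: 31 (3R)-5-[(5,7-dimethoxy-2-methyl-4-oxo-4H-chromen-6-yl)methyl]-6,8-diisopropoxy-3,7-dimethylisochroman-1-one, via aryloxycrotonic acid 29 (not isolated), via mixed anhydride 30 (not isolated)
Conditions: TFA-CH2Cl2 (1:1), rt; then (CF3CO)2O, rt to 35 °C
Reagents that add atoms: none
Why: TFA removes the tert-butyl group, TFAA turns the acid into a mixed anhydride whose acylium ion has ketene-oxocarbenium character and can rotate from E to Z, and intramolecular Friedel-Crafts acylation (six-membered closure) at either of the two equivalent positions ortho to the aryloxy oxygen, each also activated by an ortho and a para methoxy group, gives the 6-substituted chromone under acidity mild enough for the isopropyl ethers and the CH2 bridge.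

Step 14
Reactants: 31 (3R)-5-[(5,7-dimethoxy-2-methyl-4-oxo-4H-chromen-6-yl)methyl]-6,8-diisopropoxy-3,7-dimethylisochroman-1-one
Product: 32 (3R)-6,8-dihydroxy-5-[(5-hydroxy-7-methoxy-2-methyl-4-oxo-4H-chromen-6-yl)methyl]-3,7-dimethylisochroman-1-one (CNP0180307.1)
Conditions: BCl3 (excess), CH2Cl2, −78 °C to 0 °C, then rt as needed; 1 M HCl work-up
Reagents that add atoms: none
Why: BCl3 cleaves the 5-OMe and 8'-O-i-Pr groups through six-membered chelates with the adjacent carbonyl groups and the 6'-O-i-Pr group through its secondary alkyl-oxygen bond, whereas the unchelated 7-OMe group, the lactone and the stereocentre are not attacked at or below room temperature (selective Lewis acid ether cleavage).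

**Compound list**

1 | 4-hydroxy-2,6-dimethoxybenzaldehyde | COc1cc(O)cc(OC)c1C=O | starting material
2 | 4-(benzyloxy)-2,6-dimethoxybenzaldehyde | COc1cc(OCc2ccccc2)cc(OC)c1C=O | intermediate
3 | Meldrum's acid | CC1(C)OC(=O)CC(=O)O1 | starting material
4 | 5-[4-(benzyloxy)-2,6-dimethoxybenzylidene]-2,2-dimethyl-1,3-dioxane-4,6-dione | COc1cc(OCc2ccccc2)cc(OC)c1C=C1C(=O)OC(C)(C)OC1=O | intermediate
5 | 5-[4-(benzyloxy)-2,6-dimethoxybenzyl]-2,2-dimethyl-1,3-dioxane-4,6-dione | COc1cc(OCc2ccccc2)cc(OC)c1CC1C(=O)OC(C)(C)OC1=O | intermediate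
6 | 2-[4-(benzyloxy)-2,6-dimethoxybenzyl]malonic acid | COc1cc(OCc2ccccc2)cc(OC)c1CC(C(=O)O)C(=O)O | intermediate
7 | 3-[4-(benzyloxy)-2,6-dimethoxyphenyl]propanoic acid | COc1cc(OCc2ccccc2)cc(OC)c1CCC(=O)O | intermediate
8 | methyl propionate | CCC(=O)OC | starting material
9 | 3-[4-(benzyloxy)-2,6-dimethoxyphenyl]-1-(imidazol-1-yl)propan-1-one | COc1cc(OCc2ccccc2)cc(OC)c1CCC(=O)n1ccnc1 | intermediate
10 | lithium 1-methoxyprop-1-en-1-olate | [Li+].CC=C([O-])OC | intermediate
11 | methyl 5-[4-(benzyloxy)-2,6-dimethoxyphenyl]-2-methyl-3-oxopentanoate (racemic) | COC(=O)C(C)C(=O)CCc1c(OC)cc(OCc2ccccc2)cc1OC | intermediate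
12 | methyl 5-[4-(benzyloxy)-2,6-dimethoxyphenyl]-2-methyl-3-(trimethylsilyloxy)pent-2-enoate | COC(=O)C(C)=C(CCc1c(OC)cc(OCc2ccccc2)cc1OC)O[Si](C)(C)C | intermediate
13 | lithium dienolate of 12 | [Li+].COC([O-])=C(C)/C(O[Si](C)(C)C)=C/Cc1c(OC)cc(OCc2ccccc2)cc1OC | intermediate
14 | (3Z)-5-[4-(benzyloxy)-2,6-dimethoxyphenyl]-1-methoxy-2-methyl-1,3-bis(trimethylsilyloxy)penta-1,3-diene | COC(O[Si](C)(C)C)=C(C)/C(O[Si](C)(C)C)=C/Cc1c(OC)cc(OCc2ccccc2)cc1OC | intermediate
15 | methyl propiolate | C#CC(=O)OC | starting material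
16 | (R)-propylene oxide | C[C@@H]1CO1 | starting material
17 | lithium 3-methoxy-3-oxoprop-1-yn-1-ide | [Li+].[C-]#CC(=O)OC | intermediate
18 | methyl (R)-5-hydroxyhex-2-ynoate | COC(=O)C#CC[C@@H](C)O | intermediate
19 | methyl (R)-5-(tert-butyldimethylsilyloxy)hex-2-ynoate | COC(=O)C#CC[C@@H](C)O[Si](C)(C)C(C)(C)C | intermediate
20 | cyclohexa-1,4-diene cycloadduct (ring sp3 centres undefined, side-chain R) | COC(=O)C1=C(C[C@@H](C)O[Si](C)(C)C(C)(C)C)C(Cc2c(OC)cc(OCc3ccccc3)cc2OC)C(O[Si](C)(C)C)=C(C)C1(OC)O[Si](C)(C)C | intermediate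
21 | 4,6-bis(trimethylsilyl) ether of 22 | COC(=O)c1c(O[Si](C)(C)C)c(C)c(O[Si](C)(C)C)c(Cc2c(OC)cc(OCc3ccccc3)cc2OC)c1C[C@@H](C)O[Si](C)(C)C(C)(C)C | intermediate
22 | methyl 3-[4-(benzyloxy)-2,6-dimethoxybenzyl]-2-[(2R)-2-(tert-butyldimethylsilyloxy)propyl]-4,6-dihydroxy-5-methylbenzoate | COC(=O)c1c(O)c(C)c(O)c(Cc2c(OC)cc(OCc3ccccc3)cc2OC)c1C[C@@H](C)O[Si](C)(C)C(C)(C)C | intermediate
23 | methyl 3-[4-(benzyloxy)-2,6-dimethoxybenzyl]-2-[(2R)-2-(tert-butyldimethylsilyloxy)propyl]-4,6-diisopropoxy-5-methylbenzoate | COC(=O)c1c(OC(C)C)c(C)c(OC(C)C)c(Cc2c(OC)cc(OCc3ccccc3)cc2OC)c1C[C@@H](C)O[Si](C)(C)C(C)(C)C | intermediate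
24 | methyl 3-[4-(benzyloxy)-2,6-dimethoxybenzyl]-2-[(2R)-2-hydroxypropyl]-4,6-diisopropoxy-5-methylbenzoate | COC(=O)c1c(OC(C)C)c(C)c(OC(C)C)c(Cc2c(OC)cc(OCc3ccccc3)cc2OC)c1C[C@@H](C)O | intermediate
25 | (3R)-5-[4-(benzyloxy)-2,6-dimethoxybenzyl]-6,8-diisopropoxy-3,7-dimethylisochroman-1-one | COc1cc(OCc2ccccc2)cc(OC)c1Cc1c(OC(C)C)c(C)c(OC(C)C)c2c1C[C@@H](C)OC2=O | intermediate
26 | (3R)-5-(4-hydroxy-2,6-dimethoxybenzyl)-6,8-diisopropoxy-3,7-dimethylisochroman-1-one | COc1cc(O)cc(OC)c1Cc1c(OC(C)C)c(C)c(OC(C)C)c2c1C[C@@H](C)OC2=O | intermediate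
27 | tert-butyl but-2-ynoate | CC#CC(=O)OC(C)(C)C | starting material
28 | tert-butyl (E)-3-(4-{[(3R)-6,8-diisopropoxy-3,7-dimethyl-1-oxoisochroman-5-yl]methyl}-3,5-dimethoxyphenoxy)but-2-enoate | COc1cc(O/C(C)=C/C(=O)OC(C)(C)C)cc(OC)c1Cc1c(OC(C)C)c(C)c(OC(C)C)c2c1C[C@@H](C)OC2=O | intermediate
29 | (E)-3-(4-{[(3R)-6,8-diisopropoxy-3,7-dimethyl-1-oxoisochroman-5-yl]methyl}-3,5-dimethoxyphenoxy)but-2-enoic acid | COc1cc(O/C(C)=C/C(=O)O)cc(OC)c1Cc1c(OC(C)C)c(C)c(OC(C)C)c2c1C[C@@H](C)OC2=O | intermediate
30 | mixed anhydride of 29 with trifluoroacetic acid (E/Z mobile) | COc1cc(OC(C)=CC(=O)OC(=O)C(F)(F)F)cc(OC)c1Cc1c(OC(C)C)c(C)c(OC(C)C)c2c1C[C@@H](C)OC2=O | intermediate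
31 | (3R)-5-[(5,7-dimethoxy-2-methyl-4-oxo-4H-chromen-6-yl)methyl]-6,8-diisopropoxy-3,7-dimethylisochroman-1-one | COc1cc2oc(C)cc(=O)c2c(OC)c1Cc1c(OC(C)C)c(C)c(OC(C)C)c2c1C[C@@H](C)OC2=O | intermediate
32 | (3R)-6,8-dihydroxy-5-[(5-hydroxy-7-methoxy-2-methyl-4-oxo-4H-chromen-6-yl)methyl]-3,7-dimethylisochroman-1-one | COc1cc2oc(C)cc(=O)c2c(O)c1Cc1c(O)c(C)c(O)c2c1C[C@@H](C)OC2=O | target

**Totals**

Total step count: 14. Longest linear sequence: 12 steps (steps 1-5 and 8-14, from 1).

**Steps most likely to fail**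

1. Step 8.
   - What may go wrong: both bond-forming termini are substituted, so the cycloaddition may be slower than thermal silyl migration and adventitious hydrolysis of the diene. The diene would then be consumed before it is trapped.
   - Fallback (sets out from 19 and 2, returns at 23): the arene is made first with an unhindered diene and the bridge is attached afterwards. Methyl 2-methylacetoacetate is silylated as in steps 4 and 5 to methyl 2-methyl-3-(trimethylsilyloxy)but-2-enoate F1 and then 1-methoxy-2-methyl-1,3-bis(trimethylsilyloxy)buta-1,3-diene F2. The unsubstituted terminus of this diene adds to 19 under the conditions of step 8 to give methyl 2,4-dihydroxy-3-methyl-6-[(2R)-2-(tert-butyldimethylsilyloxy)propyl]benzoate F3. NIS in MeCN iodinates the only free ring position to give methyl 2,4-dihydroxy-5-iodo-3-methyl-6-[(2R)-2-(tert-butyldimethylsilyloxy)propyl]benzoate F4. 2-Iodopropane and Cs2CO3 then give methyl 5-iodo-2,4-diisopropoxy-3-methyl-6-[(2R)-2-(tert-butyldimethylsilyloxy)propyl]benzoate F5. Iodine-magnesium exchange with i-PrMgCl·LiCl (THF, −20 to 0 °C; the hindered ester is spared) gives the arylmagnesium chloride F6. This adds to aldehyde 2 to give the diarylcarbinol F7 as an epimer mixture. Ionic hydrogenation (Et3SiH, TFA, CH2Cl2, −20 °C) removes the doubly benzylic hydroxyl and rejoins the route at 23.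

2. Step 13.
   - What may go wrong: ipso-protonation of the electron-rich ring may be followed by cleavage or migration of the CH2 bridge. E-to-Z equilibration may be incomplete. C-trifluoroacetylation may compete with ring closure.
   - Fallback (sets out from 26, returns at 31): the pyranone is closed without any strong acid. NIS (1 equiv, CH2Cl2, −20 °C) gives (3R)-5-(4-hydroxy-3-iodo-2,6-dimethoxybenzyl)-6,8-diisopropoxy-3,7-dimethylisochroman-1-one F8. A palladium-catalysed carbonylative Sonogashira annulation (PdCl2(dppf), CO 1 atm, propyne, Et2NH, 60 °C) then passes through (3R)-5-[3-(but-2-ynoyl)-4-hydroxy-2,6-dimethoxybenzyl]-6,8-diisopropoxy-3,7-dimethylisochroman-1-one F9. This closes by amine-mediated 6-endo oxa-Michael addition to 31.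

3. Step 12.
   - What may go wrong: conjugate addition to the β-methyl alkynoate may be slow. Base-induced isomerisation and oligomerisation of the acceptor would then use it up before the C-O bond is made.
   - Fallback (sets out from 26, returns at 31): the carbon-carbon bond is made first and the C-O bond last. Friedel-Crafts acetylation ortho to the phenol (Ac2O, BF3·OEt2, CH2Cl2, 0 °C to rt) gives (3R)-5-(3-acetyl-4-hydroxy-2,6-dimethoxybenzyl)-6,8-diisopropoxy-3,7-dimethylisochroman-1-one F10. Condensation with N,N-dimethylacetamide dimethyl acetal (toluene, 100 °C) gives (3R)-5-{3-[(E)-3-(dimethylamino)but-2-enoyl]-4-hydroxy-2,6-dimethoxybenzyl}-6,8-diisopropoxy-3,7-dimethylisochroman-1-one F11. Warm acetic acid closes the ring by addition-elimination to 31.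

**Further compounds**

F1 | step 8 | methyl 2-methyl-3-(trimethylsilyloxy)but-2-enoate | COC(=O)C(C)=C(C)O[Si](C)(C)C
F2 | step 8 | 1-methoxy-2-methyl-1,3-bis(trimethylsilyloxy)buta-1,3-diene | COC(O[Si](C)(C)C)=C(C)C(=C)O[Si](C)(C)C
F3 | step 8 | methyl 2,4-dihydroxy-3-methyl-6-[(2R)-2-(tert-butyldimethylsilyloxy)propyl]benzoate | COC(=O)c1c(O)c(C)c(O)cc1C[C@@H](C)O[Si](C)(C)C(C)(C)C
F4 | step 8 | methyl 2,4-dihydroxy-5-iodo-3-methyl-6-[(2R)-2-(tert-butyldimethylsilyloxy)propyl]benzoate | COC(=O)c1c(O)c(C)c(O)c(I)c1C[C@@H](C)O[Si](C)(C)C(C)(C)C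
F5 | step 8 | methyl 5-iodo-2,4-diisopropoxy-3-methyl-6-[(2R)-2-(tert-butyldimethylsilyloxy)propyl]benzoate | COC(=O)c1c(OC(C)C)c(C)c(OC(C)C)c(I)c1C[C@@H](C)O[Si](C)(C)C(C)(C)C
F6 | step 8 | arylmagnesium chloride from F5 | COC(=O)c1c(OC(C)C)c(C)c(OC(C)C)c([Mg]Cl)c1C[C@@H](C)O[Si](C)(C)C(C)(C)C
F7 | step 8 | methyl 3-{[4-(benzyloxy)-2,6-dimethoxyphenyl](hydroxy)methyl}-2-[(2R)-2-(tert-butyldimethylsilyloxy)propyl]-4,6-diisopropoxy-5-methylbenzoate (carbinol epimers) | COC(=O)c1c(OC(C)C)c(C)c(OC(C)C)c(C(O)c2c(OC)cc(OCc3ccccc3)cc2OC)c1C[C@@H](C)O[Si](C)(C)C(C)(C)C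
F8 | step 13 | (3R)-5-(4-hydroxy-3-iodo-2,6-dimethoxybenzyl)-6,8-diisopropoxy-3,7-dimethylisochroman-1-one | COc1cc(O)c(I)c(OC)c1Cc1c(OC(C)C)c(C)c(OC(C)C)c2c1C[C@@H](C)OC2=O
F9 | step 13 | (3R)-5-[3-(but-2-ynoyl)-4-hydroxy-2,6-dimethoxybenzyl]-6,8-diisopropoxy-3,7-dimethylisochroman-1-one | COc1cc(O)c(C(=O)C#CC)c(OC)c1Cc1c(OC(C)C)c(C)c(OC(C)C)c2c1C[C@@H](C)OC2=O
F10 | step 12 | (3R)-5-(3-acetyl-4-hydroxy-2,6-dimethoxybenzyl)-6,8-diisopropoxy-3,7-dimethylisochroman-1-one | COc1cc(O)c(C(C)=O)c(OC)c1Cc1c(OC(C)C)c(C)c(OC(C)C)c2c1C[C@@H](C)OC2=O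
F11 | step 12 | (3R)-5-{3-[(E)-3-(dimethylamino)but-2-enoyl]-4-hydroxy-2,6-dimethoxybenzyl}-6,8-diisopropoxy-3,7-dimethylisochroman-1-one | COc1cc(O)c(C(=O)/C=C(\C)N(C)C)c(OC)c1Cc1c(OC(C)C)c(C)c(OC(C)C)c2c1C[C@@H](C)OC2=O
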